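Everything rests on disconnecting the two bonds that flank the dihydrofuran oxygen O1: the C7–CH2 bond of the prenyl group on benzene ring B and the O1–C2 bond of dihydrofuran ring D. Because O1 carries prenyl on one ortho carbon (C7) and the C3a–C3–C2 chain on the other (C3a), heating a 1,1-dimethylallyl aryl ether that bears an ortho threo epoxy carbinol (silylated, para carbon blocked by bromine) should move the allyl unit to C7 by [3,3] shift and let the freed O1 close ring D by epoxide opening with inversion, fixing C2 trans to C3. The bromide is later turned into an alkyne and annulated with CO and an iodophloroglucinol triacetate to the flavone.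

Key step: step 6

Remark on the chemistry: the (2S,3S) descriptors of the target correspond to a trans arrangement of the C2 hydroxyisopropyl group and the C3 hydroxyl, and because 3-hydroxy-2,3-dihydrobenzofurans dehydrate to benzofurans under acid, every operation after ring closure is kept neutral or basic.

Step 1
Reactants: 1 5-bromosalicylaldehyde; 2 3-chloro-3-methylbut-1-yne
Product: 3 5-bromo-2-(2-methylbut-3-yn-2-yloxy)benzaldehyde
Conditions: CuCl2·2H2O (1 mol %), DBU, MeCN, 0 °C to rt
Reagents that add atoms: none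
Why: Copper-catalysed O-alkylation of a phenoxide by a tertiary propargylic chloride is the standard entry to aryl 1,1-dimethylpropargyl ethers and is favoured by an acidic phenol such as this one, the aldehyde and the aryl bromide being spectators.

Step 2
Reactants: 3 5-bromo-2-(2-methylbut-3-yn-2-yloxy)benzaldehyde
Product: 4 5-bromo-2-(2-methylbut-3-en-2-yloxy)benzaldehyde
Conditions: H2 (1 atm), Pd/CaCO3 poisoned with Pb(OAc)2, quinoline, EtOAc, rt, stopped after 1 equiv H2
Reagents that add atoms: none
Why: Lindlar semihydrogenation of a terminal alkyne stops at the vinyl group on the lead-poisoned catalyst, and the aryl bromide, aldehyde and tertiary ether are not reduced at 1 atm and room temperature.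

Step 3
Reactants: 4 5-bromo-2-(2-methylbut-3-en-2-yloxy)benzaldehyde; 5 2-methylprop-1-enylmagnesium bromide
Product: 7 (R)-1-[5-bromo-2-(2-methylbut-3-en-2-yloxy)phenyl]-3-methylbut-2-en-1-ol, via bis(2-methylprop-1-enyl)zinc 6 (not isolated)
Conditions: 5 (2.4 equiv), ZnCl2 (1.2 equiv), THF, 0 °C; solvent switch to toluene, N,N,N',N'-tetraethylethylenediamine; (2R)-3-exo-morpholinoisoborneol [(+)-MIB, 10 mol %], then 4, 0 °C; then H2O
Reagents that add atoms: none
Why: Amino-alcohol-catalysed enantioselective alkenylzinc addition to an aryl aldehyde, in which the zinc–ligand chelate delivers the 2-methylpropenyl group to one aldehyde face; the (2R) ligand is chosen for Re-face attack (the mirror image of the Si-face sense expected for the (2S) ligand) so that the new carbinol centre is (R), and the diamine ties up magnesium halide that would otherwise promote racemic addition.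

Step 4
Reactants: 7 (R)-1-[5-bromo-2-(2-methylbut-3-en-2-yloxy)phenyl]-3-methylbut-2-en-1-ol
Product: 8 (S)-[5-bromo-2-(2-methylbut-3-en-2-yloxy)phenyl][(R)-3,3-dimethyloxiran-2-yl]methanol (threo)
Conditions: m-CPBA (1.1 equiv), NaHCO3, CH2Cl2, 0 °C
Reagents that add atoms: m-CPBA (3-chloroperoxybenzoic acid), OOC(=O)c1cccc(Cl)c1
Why: Hydroxyl-directed peracid epoxidation, in which allylic 1,3-strain with the cis methyl group holds the carbinol C–H in the alkene plane and the hydrogen-bonded peracid delivers oxygen to the face bearing OH, setting the oxirane CH as (R) (threo), while the electron-rich trisubstituted alkene far outpaces the monosubstituted vinyl group deactivated by its allylic oxygen.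

Step 5
Reactants: 8 (S)-[5-bromo-2-(2-methylbut-3-en-2-yloxy)phenyl][(R)-3,3-dimethyloxiran-2-yl]methanol
Product: 9 tert-butyl{(S)-[5-bromo-2-(2-methylbut-3-en-2-yloxy)phenyl][(R)-3,3-dimethyloxiran-2-yl]methoxy}dimethylsilane
Conditions: TBSCl, imidazole, DMAP (cat.), DMF, rt to 40 °C
Reagents that add atoms: TBSCl (tert-butylchlorodimethylsilane), CC(C)(C)[Si](C)(C)Cl
Why: Imidazole-mediated silylation of a secondary alcohol is routine and non-acidic, so the epoxide and the tertiary allyl ether survive, and removing the hydroxyl proton means that in step 6 neither a Payne rearrangement nor a retro-aldol-type loss of the side chain from an ipso-rearranged dienone is possible.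

Step 6
Reactants: 9 tert-butyl{(S)-[5-bromo-2-(2-methylbut-3-en-2-yloxy)phenyl][(R)-3,3-dimethyloxiran-2-yl]methoxy}dimethylsilane
Product: 12 2-[(2S,3S)-5-bromo-3-(tert-butyldimethylsilyloxy)-7-(3-methylbut-2-enyl)-2,3-dihydro-1-benzofuran-2-yl]propan-2-ol, via ortho-dienone 10 (not isolated), via ortho-prenylphenol 11 (not isolated)
Conditions: K2CO3 (1.5 equiv), degassed DMF, 130 °C, sealed tube, Ar
Reagents that add atoms: none
Why: Heat drives a concerted [3,3] shift in which the vinyl CH2 of the 1,1-dimethylallyl ether bonds to the only free ortho carbon, giving dienone 10, which enolises to ortho-prenylphenol 11 (an aromatic Claisen rearrangement, the classical way from such ethers to ortho-prenylphenols); carbonate holds 11 as its phenoxide, which then opens the epoxide as in known phenoxide–epoxide cyclisations to hydroxyisopropyl-dihydrobenzofurans. Ring D closes in the 5-exo-tet mode by back-side attack of O1 on the secondary oxirane carbon, the oxirane oxygen leaving as the tertiary alkoxide that becomes the 2-hydroxypropan-2-yl group. The new C2 centre arises by inversion of the (R)-oxirane carbon to (2S), and because the silylated carbinol carbon (C3, S) is untouched, the threo relationship is translated into the trans-2,3 ring. Two selectivities are needed: ortho over ipso migration, secured because the para carbon carries bromine and the silylated carbinol leaves the ipso dienone no exit other than reversal; and 5-exo over 6-endo opening, secured by the anionic, acid-free medium in which attack at the tertiary carbon is disfavoured. The secondary silyl ether, the aryl bromide and the new prenyl alkene should be inert to K2CO3 in DMF at this temperature.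

Step 7
Reactants: 12 2-[(2S,3S)-5-bromo-3-(tert-butyldimethylsilyloxy)-7-(3-methylbut-2-enyl)-2,3-dihydro-1-benzofuran-2-yl]propan-2-ol; 13 ethynyltrimethylsilane
Product: 14 2-[(2S,3S)-3-(tert-butyldimethylsilyloxy)-7-(3-methylbut-2-enyl)-5-[(trimethylsilyl)ethynyl]-2,3-dihydro-1-benzofuran-2-yl]propan-2-ol
Conditions: Pd(PhCN)2Cl2 (3 mol %), [(t-Bu)3PH]BF4 (6 mol %), CuI (2 mol %), i-Pr2NH, 1,4-dioxane, rt to 50 °C
Reagents that add atoms: none
Why: Sonogashira coupling, in which the bulky electron-rich tri-tert-butylphosphine lets the unhindered but electron-rich aryl bromide undergo oxidative addition near room temperature, the tertiary alcohol, silyl ether and prenyl alkene being inert.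

Step 8
Reactants: 14 2-[(2S,3S)-3-(tert-butyldimethylsilyloxy)-7-(3-methylbut-2-enyl)-5-[(trimethylsilyl)ethynyl]-2,3-dihydro-1-benzofuran-2-yl]propan-2-ol
Product: 15 (2S,3S)-5-ethynyl-2-(2-hydroxypropan-2-yl)-7-(3-methylbut-2-enyl)-2,3-dihydro-1-benzofuran-3-ol
Conditions: Bu4NF (3 equiv), THF, 0 °C to rt
Reagents that add atoms: none
Why: Fluoride-induced desilylation cleaves the alkynyl C–Si bond and the secondary O–Si bond in one basic, acid-free operation, which avoids dehydration of the 3-hydroxy-2,3-dihydrobenzofuran.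

Step 9
Reactants: 16 phloroglucinol (benzene-1,3,5-triol)
Product: 17 2-iodobenzene-1,3,5-triol
Conditions: I2 (1.0 equiv), NaHCO3, THF/H2O, 0 °C
Reagents that add atoms: iodine (I2), I-I
Why: Electrophilic aromatic iodination of the symmetrical, highly activated triol, whose three ring C–H positions are equivalent, so that one equivalent of iodine at 0 °C should stop at mono-substitution.

Step 10
Reactants: 17 2-iodobenzene-1,3,5-triol
Product: 18 2-iodobenzene-1,3,5-triyl triacetate
Conditions: Ac2O, pyridine, DMAP (cat.), CH2Cl2, 0 °C to rt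
Reagents that add atoms: acetic anhydride, CC(=O)OC(C)=O
Why: Exhaustive O-acetylation of phenols under nucleophilic catalysis stabilises the oxidation-prone iodotriol and installs the ortho acetate that is unmasked during step 11.

Step 11
Reactants: 15 (2S,3S)-5-ethynyl-2-(2-hydroxypropan-2-yl)-7-(3-methylbut-2-enyl)-2,3-dihydro-1-benzofuran-3-ol; 18 2-iodobenzene-1,3,5-triyl triacetate
Product: 21 5,7-dihydroxy-2-[(2S,3S)-3-hydroxy-2-(2-hydroxypropan-2-yl)-7-(3-methylbut-2-enyl)-2,3-dihydro-1-benzofuran-5-yl]-4H-chromen-4-one, via triacetoxyphenyl ynone 19 (not isolated), via flavone 5,7-diacetate 20 (not isolated)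
Conditions: PdCl2(PPh3)2 (5 mol %), thiourea (5 mol %), 1,3-bis(diphenylphosphino)propane (5 mol %), DBU, Et2NH, CO (1 atm), 40 °C; then concentrate, K2CO3, MeOH, rt
Reagents that add atoms: carbon monoxide, [C-]#[O+]
Why: Palladium-catalysed carbonylative annulation of an ortho-iodophenol acetate with a terminal alkyne, in which oxidative addition of 18 to zerovalent palladium, CO insertion and alkynylation give ynone 19, diethylamine adds to the ynone and cleaves the ortho acetate so that ring C closes in the 6-endo sense through the β-amino enone (no aurone) to 20, and carbonate-catalysed methanolysis then removes the two remaining aryl acetates without touching the alcohols, the prenyl group or either stereocentre.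

Compound list
1 | 5-bromosalicylaldehyde | O=Cc1cc(Br)ccc1O | starting material
2 | 3-chloro-3-methylbut-1-yne | CC(C)(Cl)C#C | starting material
3 | 5-bromo-2-(2-methylbut-3-yn-2-yloxy)benzaldehyde | O=Cc1cc(Br)ccc1OC(C)(C)C#C | intermediate
4 | 5-bromo-2-(2-methylbut-3-en-2-yloxy)benzaldehyde | O=Cc1cc(Br)ccc1OC(C)(C)C=C | intermediate
5 | 2-methylprop-1-enylmagnesium bromide | CC(C)=C[Mg]Br | starting material
6 | bis(2-methylprop-1-enyl)zinc (formed and consumed in the flask) | CC(C)=C[Zn]C=C(C)C | intermediate
7 | (R)-1-[5-bromo-2-(2-methylbut-3-en-2-yloxy)phenyl]-3-methylbut-2-en-1-ol | Brc1ccc(OC(C)(C)C=C)c(c1)[C@H](O)C=C(C)C | intermediate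
8 | (S)-[5-bromo-2-(2-methylbut-3-en-2-yloxy)phenyl][(R)-3,3-dimethyloxiran-2-yl]methanol | Brc1ccc(OC(C)(C)C=C)c(c1)[C@H](O)[C@H]2OC2(C)C | intermediate
9 | tert-butyl{(S)-[5-bromo-2-(2-methylbut-3-en-2-yloxy)phenyl][(R)-3,3-dimethyloxiran-2-yl]methoxy}dimethylsilane | Brc1ccc(OC(C)(C)C=C)c(c1)[C@H](O[Si](C)(C)C(C)(C)C)[C@H]2OC2(C)C | intermediate
10 | 4-bromo-2-{(S)-(tert-butyldimethylsilyloxy)[(R)-3,3-dimethyloxiran-2-yl]methyl}-6-(3-methylbut-2-enyl)cyclohexa-2,4-dien-1-one (ortho-dienone, either configuration at C6, formed in the flask) | O=C1C(CC=C(C)C)C=C(Br)C=C1[C@H](O[Si](C)(C)C(C)(C)C)[C@H]2OC2(C)C | intermediate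
11 | tert-butyl{(S)-[5-bromo-2-hydroxy-3-(3-methylbut-2-enyl)phenyl][(R)-3,3-dimethyloxiran-2-yl]methoxy}dimethylsilane (ortho-prenylphenol, present as its potassium phenoxide, formed in the flask) | CC(C)=CCc1cc(Br)cc(c1O)[C@H](O[Si](C)(C)C(C)(C)C)[C@H]2OC2(C)C | intermediate
12 | 2-[(2S,3S)-5-bromo-3-(tert-butyldimethylsilyloxy)-7-(3-methylbut-2-enyl)-2,3-dihydro-1-benzofuran-2-yl]propan-2-ol | CC(C)=CCc1cc(Br)cc2c1O[C@H](C(C)(C)O)[C@H]2O[Si](C)(C)C(C)(C)C | intermediate
13 | ethynyltrimethylsilane | C#C[Si](C)(C)C | starting material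
14 | 2-[(2S,3S)-3-(tert-butyldimethylsilyloxy)-7-(3-methylbut-2-enyl)-5-[(trimethylsilyl)ethynyl]-2,3-dihydro-1-benzofuran-2-yl]propan-2-ol | CC(C)=CCc1cc(C#C[Si](C)(C)C)cc2c1O[C@H](C(C)(C)O)[C@H]2O[Si](C)(C)C(C)(C)C | intermediate
15 | (2S,3S)-5-ethynyl-2-(2-hydroxypropan-2-yl)-7-(3-methylbut-2-enyl)-2,3-dihydro-1-benzofuran-3-ol | CC(C)=CCc1cc(C#C)cc2c1O[C@H](C(C)(C)O)[C@H]2O | intermediate
16 | phloroglucinol (benzene-1,3,5-triol) | Oc1cc(O)cc(O)c1 | starting material
17 | 2-iodobenzene-1,3,5-triol | Oc1cc(O)cc(O)c1I | intermediate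
18 | 2-iodobenzene-1,3,5-triyl triacetate | CC(=O)Oc1cc(OC(C)=O)cc(OC(C)=O)c1I | intermediate
19 | 2-{3-[(2S,3S)-3-hydroxy-2-(2-hydroxypropan-2-yl)-7-(3-methylbut-2-enyl)-2,3-dihydro-1-benzofuran-5-yl]prop-2-ynoyl}benzene-1,3,5-triyl triacetate (ynone, formed in the flask) | CC(C)=CCc1cc(C#CC(=O)c3c(OC(C)=O)cc(OC(C)=O)cc3OC(C)=O)cc2c1O[C@H](C(C)(C)O)[C@H]2O | intermediate
20 | 2-[(2S,3S)-3-hydroxy-2-(2-hydroxypropan-2-yl)-7-(3-methylbut-2-enyl)-2,3-dihydro-1-benzofuran-5-yl]-4-oxo-4H-chromene-5,7-diyl diacetate (formed in the flask) | CC(C)=CCc1cc(-c2cc(=O)c3c(OC(C)=O)cc(OC(C)=O)cc3o2)cc2c1O[C@H](C(C)(C)O)[C@H]2O | intermediate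
21 | 5,7-dihydroxy-2-[(2S,3S)-3-hydroxy-2-(2-hydroxypropan-2-yl)-7-(3-methylbut-2-enyl)-2,3-dihydro-1-benzofuran-5-yl]-4H-chromen-4-one | CC(C)=CCc1cc(-c2cc(=O)c3c(O)cc(O)cc3o2)cc2c1O[C@H](C(C)(C)O)[C@H]2O | target

Total step count: 11. Longest linear sequence: 9 (steps 1–8 and 11); steps 9 and 10 are the side branch to 18.

Steps most likely to fail

Step 6. The cascade may be undercut by heterolysis of the tertiary allyl–oxygen bond with loss of the allyl unit before the sigmatropic shift, by competing 6-endo opening at the tertiary oxirane carbon, or by thermal erosion of the epoxide. Migration of the silyl group to the new tertiary alkoxide would be harmless, since step 8 removes it from either oxygen. The fallback sets out from 4 and comes back at 12; it separates the two bond formations and moves the sigmatropic step to the aldehyde stage, where no epoxide is present. Heating 4 (N,N-diethylaniline, 150 °C) should give 5-bromo-2-hydroxy-3-(3-methylbut-2-enyl)benzaldehyde F1. TBSCl and imidazole should convert it into the aryl silyl ether 5-bromo-2-(tert-butyldimethylsilyloxy)-3-(3-methylbut-2-enyl)benzaldehyde F2. Addition of 6 under the conditions of step 3 should give the (R)-allylic alcohol F3. Ti(OiPr)4 and t-BuOOH (CH2Cl2, −20 °C), a hydroxyl-directed epoxidation that leaves the isolated prenyl alkene alone, should give the threo epoxy alcohol F4. Bu4NF (THF, 0 °C) should unmask the phenoxide, which closes ring D by the same 5-exo opening to the diol (2S,3S)-5-bromo-2-(2-hydroxypropan-2-yl)-7-(3-methylbut-2-enyl)-2,3-dihydro-1-benzofuran-3-ol F5. Selective silylation of its secondary hydroxyl (TBSCl, imidazole) returns 12.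

Step 11. The three-component carbonylation may stall at the doubly ortho-substituted aryl iodide, lose acetates before oxidative addition, or leak into direct alkyne–aryl coupling without CO uptake. The fallback sets out from 15 and comes back at 19; it replaces CO insertion by acylation of the alkyne. Commercial 2,4,6-trihydroxybenzoic acid should be peracetylated (Ac2O, pyridine) to 2,4,6-triacetoxybenzoic acid F6 and converted with oxalyl chloride and catalytic DMF into 2,4,6-triacetoxybenzoyl chloride F7. This hindered acid chloride should acylate the alcohols of 15 only slowly in the absence of DMAP. Its coupling with 15 (PdCl2(PPh3)2, CuI, Et3N, THF, rt) should give ynone 19, which is carried on with Et2NH and then K2CO3/MeOH through 20 to 21 as in the second half of step 11.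

Step 3. Facial selectivity may be eroded by uncatalysed background addition, promoted by residual magnesium salts or by coordination of the ortho ether oxygen to zinc. The fallback sets out from 4 and comes back at 7; it replaces asymmetric catalysis by resolution. Direct addition of 5 to 4 (THF, −78 °C) should give the racemic alcohol rac-1-[5-bromo-2-(2-methylbut-3-en-2-yloxy)phenyl]-3-methylbut-2-en-1-ol F8. Esterification with (S)-2-methoxy-2-phenylacetic acid (DCC, DMAP) should give two diastereomeric esters separable by chromatography, the one from the (R)-carbinol being (R)-1-[5-bromo-2-(2-methylbut-3-en-2-yloxy)phenyl]-3-methylbut-2-enyl (S)-2-methoxy-2-phenylacetate F9. Saponification (LiOH, THF/H2O, 0 °C) returns 7.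

Further compounds
F1 | step 6 | 5-bromo-2-hydroxy-3-(3-methylbut-2-enyl)benzaldehyde | O=Cc1cc(Br)cc(CC=C(C)C)c1O
F2 | step 6 | 5-bromo-2-(tert-butyldimethylsilyloxy)-3-(3-methylbut-2-enyl)benzaldehyde | O=Cc1cc(Br)cc(CC=C(C)C)c1O[Si](C)(C)C(C)(C)C
F3 | step 6 | (R)-1-[5-bromo-2-(tert-butyldimethylsilyloxy)-3-(3-methylbut-2-enyl)phenyl]-3-methylbut-2-en-1-ol | CC(C)=CCc1cc(Br)cc(c1O[Si](C)(C)C(C)(C)C)[C@H](O)C=C(C)C
F4 | step 6 | (S)-[5-bromo-2-(tert-butyldimethylsilyloxy)-3-(3-methylbut-2-enyl)phenyl][(R)-3,3-dimethyloxiran-2-yl]methanol | CC(C)=CCc1cc(Br)cc(c1O[Si](C)(C)C(C)(C)C)[C@H](O)[C@H]2OC2(C)C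
F5 | step 6 | (2S,3S)-5-bromo-2-(2-hydroxypropan-2-yl)-7-(3-methylbut-2-enyl)-2,3-dihydro-1-benzofuran-3-ol | CC(C)=CCc1cc(Br)cc2c1O[C@H](C(C)(C)O)[C@H]2O
F6 | step 11 | 2,4,6-triacetoxybenzoic acid | CC(=O)Oc1cc(OC(C)=O)c(C(=O)O)c(OC(C)=O)c1
F7 | step 11 | 2,4,6-triacetoxybenzoyl chloride | CC(=O)Oc1cc(OC(C)=O)c(C(Cl)=O)c(OC(C)=O)c1
F8 | step 3 | rac-1-[5-bromo-2-(2-methylbut-3-en-2-yloxy)phenyl]-3-methylbut-2-en-1-ol | Brc1ccc(OC(C)(C)C=C)c(c1)C(O)C=C(C)C
F9 | step 3 | (R)-1-[5-bromo-2-(2-methylbut-3-en-2-yloxy)phenyl]-3-methylbut-2-enyl (S)-2-methoxy-2-phenylacetate | Brc1ccc(OC(C)(C)C=C)c(c1)[C@H](OC(=O)[C@@H](OC)c1ccccc1)C=C(C)C
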